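Numbering used throughout: building blocks **1**, **2**, **6**; Grignard **3**; ring A intermediates **4**, **5**; ring B intermediates **7**, **8**, **9**; borane **10**; coupled acetal **11**; cyclisation precursor **12**; macrocyclic dialdehyde **13**; bis-formate **14**; macrocyclic diol methyl ether **15**; target **16**.

## The problem

Compound **16** is a 20-membered meta,para-cyclophane. Ring A is a 5-alkylresorcinol unit (ether carbon A1, hydroxyl carbon A3, chain carbon A5) and ring B a 2-aryloxyresorcinol unit (ether carbon B1 between hydroxyl carbons B2 and B6, chain carbon B4). The rings are joined twice: through a diaryl ether oxygen and through an unbranched chain of twelve methylene groups (C1 on B4 to C12 on A5). There is no stereocentre, so the tasks are ring closure, regiochemistry and late handling of three phenols. The hardest bond is O–B1: with two ortho oxygens, ring B in its native oxidation pattern is too electron-rich for nucleophilic substitution and too hindered for easy copper- or palladium-mediated etherification. Ring A has two equivalent oxygens, so one must be masked to leave a single defined nucleophile. The saturated chain offers no handle, so both aryl–CH2 bonds must come from sp3–sp2 couplings that leave no functional group behind. The free phenols are sensitive to oxidants and to base in air and should be unveiled only at the end. The enabling feature is the symmetric pair of hydroxyls at B2 and B6: carried as formyl groups they make B1 of a 2-fluoroisophthalaldehyde strongly electrophilic, and each formyl is afterwards exchanged for hydroxyl by Dakin oxidation.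

## Retrosynthesis

**16 ⇒ 15.** The O–CH3 bond at A3 is cut last. The methyl ether is what remains of the desymmetrisation of ring A, it tolerates palladium, borane, carbonate and peracid, and its removal with BBr3 does not endanger a diaryl ether. Precursor **15** differs from the target by this one cap.

**15 ⇒ 13 (through 14).** The C–O bonds at B2 and B6 are traced back to C–CHO bonds. Carrying these oxygens as ethers would leave B1 inert; carrying them as formyl groups makes B1 the most electrophilic site in the molecule. The forward reaction must be a double aryl migration on a ring that bears an ortho aryloxy donor (Dakin-type Baeyer–Villiger, then formate cleavage).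

**13 ⇒ 12.** The O–B1 bond is cut, so the most hindered bond of the target closes the ring. Cutting a chain C–C bond instead would leave the same hindered ether to be made intermolecularly. Cutting O–A1 would require a 2,6-disubstituted phenol to couple to an unactivated arene. Precursor **12** is acyclic, with one free phenol and one fluoride between two formyl groups. The forward step is an intramolecular SNAr that must beat oligomerisation.

**12 ⇒ 11 ⇒ 5 + 9.** The C1–B4 bond is cut by a B-alkyl Suzuki–Miyaura disconnection. This splits the molecule into a ring A alkene (**5**) and a ring B bromide (**9**) of similar size. The formyl groups travel as dioxolanes (**11**, **9**) for two reasons: 9-BBN reduces aldehydes, and free formyl groups would let phenoxide attack the fluoride during the coupling. Acid then releases **12** with the phenol protonated.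

**5 ⇒ 4 ⇒ 1 + 2 (through 3).** The C12–A5 bond is cut by a Kumada disconnection between Grignard **3** (from bromoalkene **1**) and bromoarene **2**. The whole chain arrives in one piece, with its terminal alkene as the handle for the later coupling. Thiolate demethylation of symmetric **4** stops after one ether, which supplies the single nucleophilic oxygen of **5**.

**9 ⇒ 8 ⇒ 7 ⇒ 6.** Only functional-group changes remain on ring B: acetals from dialdehyde **8**, which comes from tetrabromide **7**, which comes from xylene **6**. Halogen pattern and substitution are bought, so no regiochemical problem arises.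

## Roads not taken

**Alternative 1:** The cut runs through ring A itself. Diazo enone A1 carries the ether oxygen as a silyl ynol ether on B1. On irradiation, Wolff rearrangement gives a vinylketene, which adds [2+2] to the ynol ether; 4π opening, 6π closure and tautomerisation then give the macrocyclic silylphenol A2. Ring A and the macrocycle form together (bonds A5–A6, A2–A3, A1–A6, A3–A4).
- Merits: the crowded B1 oxygen is attached early by O-alkynylation of a syringol-type phenol, ring B arrives fully oxygenated so no Dakin step is needed, and the bond count of the cascade is outstanding. In elegance this road is ahead.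
- Weak points: the ketene–alkyne cycloaddition is a capture of a short-lived intermediate. As a 20-membered ring closure at high dilution it competes with ketene dimerisation and with trapping by adventitious nucleophiles. A1 combines a diazo ketone, a 1,1-disubstituted enone and an aryl ynol ether at the ends of a C12 chain, which is long to assemble. Afterwards the silyl group between two oxygens and two methyl ethers must be removed.
- Comparison: the chosen plan offers a ground-state ionic closure whose rate is set by base, temperature and dilution, and a precursor reached in seven routine operations.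

**Alternative 2:** The cut is O–A1 with ring A in dihydro-keto form. The hindered phenoxide of chloroenone A3 adds to the chlorine-bearing carbon of the tethered 3-chlorocyclohexenone and chloride leaves, giving racemic aryloxyenone A4. Dehydrogenation to the phenol and two demethylations would follow.
- Merits: the polarity is natural, since the hindered oxygen is the nucleophile and the electrophile is an open, reactive sp2 carbon. Ring B comes from syringyl materials with all oxygens in place. On the ring B side this road is better.
- Weak points: ring A must be built as a 5-alkylcyclohexane-1,3-dione and chlorinated while the ring B phenol is separately protected. Aromatisation needs an oxidant next to an electron-rich arene and risks loss of the aryloxy group from the vinylogous ester. A stereocentre is made only to be destroyed.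
- Comparison: the ring closures are of similar reliability. The chosen plan must set its double Dakin oxidation against the aromatisation here, but it keeps both rings aromatic and takes them from simple bromoarenes, which saves steps.

**Alternative 3:** The cut is the chain bond C3–C4, with the diaryl ether already in place. The zerovalent palladium complex Pd(PPh3)4 ionises the cinnamyl carbonate of A5, and the tethered bis(phenylsulfonyl)methyl carbanion attacks the allyl terminus remote from the arene to give macrocyclic (E)-styrene A6.
- Merits: palladium-allyl closures with soft bis-sulfonyl carbanions are among the most dependable large-ring C–C bond formations and tolerate higher concentration. As a ring-closing event this is probably more reliable than the SNAr.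
- Weak points: the hindered O–B1 bond is not solved but moved to an intermolecular coupling. After closure, alkene hydrogenation, double desulfonylation and threefold demethylation add nothing to the skeleton. Two functionalised chain halves must be prepared.
- Comparison: the chosen plan is clearly shorter and uses its activating groups twice, once to form the hard bond and once as the source of the B2 and B6 hydroxyls.

Key step: step 8

Assumption: the target is achiral and **1**, **2** and **6** are taken as purchasable. In the phane names, superatom 1 is ring A (1¹ = A1, 1³ = A5, 1⁵ = A3), atom 2 is the ether oxygen, superatom 3 is ring B (3¹ = B1, 3²/3⁶ = B2/B6, 3⁴ = B4), and atoms 4–15 are C1–C12.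

## Route

Step 1
Reactants: 1 12-bromododec-1-ene; 2 1-bromo-3,5-dimethoxybenzene
Product: 4 1-(dodec-11-en-1-yl)-3,5-dimethoxybenzene, via dodec-11-en-1-ylmagnesium bromide 3 (not isolated)
Conditions: Mg, I2 (cat.), THF, 40 °C; then 2, Pd(dppf)Cl2 (2 mol %), THF, reflux
Reagents that add atoms: magnesium, [Mg] (kept only in intermediate 3)
Why: Kumada–Corriu sp3–sp2 coupling; the primary Grignard transmetalates to the arylpalladium bromide from 2, and the wide bite angle of dppf favours reductive elimination over β-hydride elimination. The remote terminal alkene should not interfere.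

Step 2
Reactants: 4 1-(dodec-11-en-1-yl)-3,5-dimethoxybenzene
Product: 5 3-(dodec-11-en-1-yl)-5-methoxyphenol
Conditions: NaSEt (4 equiv), DMF, 140 °C; then 1 M HCl
Reagents that add atoms: none
Why: SN2 O-demethylation by ethanethiolate at the methyl carbon. The phenoxide formed after the first cleavage is too poor a leaving group for a second, so the reaction should stop at the monophenol, as is usual for 5-alkylresorcinol dimethyl ethers; the unactivated alkene is inert to thiolate without radicals.

Step 3
Reactants: 6 5-bromo-2-fluoro-1,3-dimethylbenzene
Product: 7 5-bromo-1,3-bis(dibromomethyl)-2-fluorobenzene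
Conditions: NBS (4.6 equiv), AIBN (cat.), PhCF3, reflux, visible light
Reagents that add atoms: N-bromosuccinimide, O=C1CCC(=O)N1Br
Why: Wohl–Ziegler benzylic bromination taken to the gem-dibromide at both methyl groups. A third bromine at an ortho-flanked carbon is sterically retarded, and aryl C–Br and C–F bonds are inert to bromine radicals.

Step 4
Reactants: 7 5-bromo-1,3-bis(dibromomethyl)-2-fluorobenzene
Product: 8 5-bromo-2-fluorobenzene-1,3-dicarbaldehyde
Conditions: AgNO3 (4.4 equiv), acetone/H2O, reflux
Reagents that add atoms: water, O
Why: Silver-assisted hydrolysis of benzylic gem-dibromides; Ag+ abstracts bromide, water captures the cation and the bromohydrin collapses to the aldehyde. The medium is acidic, so water should not displace the fluoride that the new formyl groups activate.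

Step 5
Reactants: 8 5-bromo-2-fluorobenzene-1,3-dicarbaldehyde
Product: 9 2,2'-(5-bromo-2-fluoro-1,3-phenylene)bis(1,3-dioxolane)
Conditions: HOCH2CH2OH, p-TsOH·H2O (cat.), toluene, reflux (Dean–Stark)
Reagents that add atoms: ethylene glycol, OCCO
Why: Acid-catalysed acetalisation with azeotropic water removal. The dioxolanes switch off SNAr activation of the C–F carbon and protect the carbonyls from borane and aqueous base in step 6.

Step 6
Reactants: 5 3-(dodec-11-en-1-yl)-5-methoxyphenol; 9 2,2'-(5-bromo-2-fluoro-1,3-phenylene)bis(1,3-dioxolane)
Product: 11 3-{12-[3,5-bis(1,3-dioxolan-2-yl)-4-fluorophenyl]dodecyl}-5-methoxyphenol, via the O-borylated B-alkyl-9-BBN borane 10 (not isolated)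
Conditions: 5, 9-BBN (2.3 equiv), THF, 0 °C to rt; then 9, Pd(dppf)Cl2 (5 mol %), 3 M aq K3PO4, DMF, 60 °C
Reagents that add atoms: 9-borabicyclo[3.3.1]nonane, B1C2CCCC1CCC2 (kept only in intermediate 10)
Why: Anti-Markovnikov hydroboration of the terminal alkene followed by B-alkyl Suzuki–Miyaura coupling at the unhindered aryl bromide. One extra equivalent of 9-BBN is allowed for the phenolic O–H, whose borinate the aqueous base hydrolyses; the fluoride between two acetals is not activated toward the phenoxide.

Step 7
Reactants: 11 3-{12-[3,5-bis(1,3-dioxolan-2-yl)-4-fluorophenyl]dodecyl}-5-methoxyphenol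
Product: 12 2-fluoro-5-[12-(3-hydroxy-5-methoxyphenyl)dodecyl]benzene-1,3-dicarbaldehyde
Conditions: 2 M HCl, THF, rt
Reagents that add atoms: water, O
Why: Aqueous acid hydrolysis of the aryl dioxolanes. Under acid the phenol stays protonated and cannot attack the newly activated fluoride, so 12 should be isolable if kept away from base.

Step 8
Reactants: 12 2-fluoro-5-[12-(3-hydroxy-5-methoxyphenyl)dodecyl]benzene-1,3-dicarbaldehyde
Product: 13 1⁵-methoxy-2-oxa-1(1,3),3(1,4)-dibenzenacyclopentadecaphane-3²,3⁶-dicarbaldehyde (20-membered diaryl ether; CHO at B2 and B6; OMe at A3)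
Conditions: Cs2CO3 (3 equiv), amine-free DMF, syringe-pump addition to about 1 mM, 40 °C, argon
Reagents that add atoms: none
Why: The caesium phenoxide at the A1 oxygen adds to B1 ipso to fluorine, giving a Meisenheimer anion whose charge is delocalised into both ortho formyl groups; loss of fluoride restores the arene (addition–elimination SNAr). The closest known reaction types are SNAr diaryl ether macrocyclisations of ortho-activated fluoroarenes and the intermolecular O-arylation of phenoxides by 2-fluorobenzaldehydes. One ring closes: the 20-membered macrocycle, by end-to-end formation of the O–B1 bond with the leaving fluoride exocyclic to the new ring; the twelve-carbon tether spans a meta-bridged ring A and a para-bridged ring B without strain. No stereocentre is formed. The selectivity needed is ring closure over intermolecular substitution, which slow addition to a dilute base suspension should secure because the stationary phenoxide concentration stays low and the substitution is irreversible. Site selectivity follows from the substrate: there is one phenol, so one nucleophilic oxygen, and one C–F carbon. Addition of phenoxide to a formyl group is reversible and unproductive, and the flat formyl groups do not hinder attack at B1. Mild temperature and amine-free solvent keep dimethylamine away from the activated fluoride.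

Step 9
Reactants: 13 1⁵-methoxy-2-oxa-1(1,3),3(1,4)-dibenzenacyclopentadecaphane-3²,3⁶-dicarbaldehyde
Product: 15 1⁵-methoxy-2-oxa-1(1,3),3(1,4)-dibenzenacyclopentadecaphane-3²,3⁶-diol, via the macrocyclic bis-formate 14 (not isolated)
Conditions: mCPBA (3 equiv), CH2Cl2, 0 °C to rt; aq Na2S2O3/NaHCO3 wash; then MeOH, Et3N (cat.), rt, argon
Reagents that add atoms: 3-chloroperoxybenzoic acid, O=C(OO)c1cccc(Cl)c1
Why: Dakin-type Baeyer–Villiger oxidation; the peracid adds to each formyl group and the ring B carbon, activated by the ortho aryloxy oxygen, migrates to oxygen in the Criegee adduct to give aryl formates 14, which methanol cleaves. The phenols appear only after the peracid is removed, and ring A is carried as the less oxidisable anisole.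

Step 10
Reactants: 15 1⁵-methoxy-2-oxa-1(1,3),3(1,4)-dibenzenacyclopentadecaphane-3²,3⁶-diol
Product: 16 2-oxa-1(1,3),3(1,4)-dibenzenacyclopentadecaphane-1⁵,3²,3⁶-triol (CNP0314249.0)
Conditions: BBr3 (5 equiv), CH2Cl2, −78 °C to rt; then H2O
Reagents that add atoms: none
Why: Lewis-acid O-demethylation; BBr3 coordinates the methoxy oxygen and bromide attacks the methyl carbon. The diaryl ether has no SN2-susceptible carbon and should survive, and the free phenols only consume extra reagent as borates that hydrolyse on work-up.

## Compound list

1 | 12-bromododec-1-ene | C=CCCCCCCCCCCBr | starting material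
2 | 1-bromo-3,5-dimethoxybenzene | COc1cc(Br)cc(OC)c1 | starting material
3 | dodec-11-en-1-ylmagnesium bromide | C=CCCCCCCCCCC[Mg]Br | intermediate (not isolated)
4 | 1-(dodec-11-en-1-yl)-3,5-dimethoxybenzene | COc1cc(CCCCCCCCCCC=C)cc(OC)c1 | intermediate
5 | 3-(dodec-11-en-1-yl)-5-methoxyphenol | COc1cc(O)cc(CCCCCCCCCCC=C)c1 | intermediate
6 | 5-bromo-2-fluoro-1,3-dimethylbenzene | Cc1cc(Br)cc(C)c1F | starting material
7 | 5-bromo-1,3-bis(dibromomethyl)-2-fluorobenzene | BrC(Br)c1cc(Br)cc(C(Br)Br)c1F | intermediate
8 | 5-bromo-2-fluorobenzene-1,3-dicarbaldehyde | O=Cc1cc(Br)cc(C=O)c1F | intermediate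
9 | 2,2'-(5-bromo-2-fluoro-1,3-phenylene)bis(1,3-dioxolane) | Fc1c(C2OCCO2)cc(Br)cc1C3OCCO3 | intermediate
10 | 9-[12-(3-methoxy-5-{[9-borabicyclo[3.3.1]nonan-9-yl]oxy}phenyl)dodecyl]-9-borabicyclo[3.3.1]nonane | COc1cc(OB2C3CCCC2CCC3)cc(CCCCCCCCCCCCB4C5CCCC4CCC5)c1 | intermediate (not isolated)
11 | 3-{12-[3,5-bis(1,3-dioxolan-2-yl)-4-fluorophenyl]dodecyl}-5-methoxyphenol | COc1cc(O)cc(CCCCCCCCCCCCc2cc(C3OCCO3)c(F)c(C4OCCO4)c2)c1 | intermediate
12 | 2-fluoro-5-[12-(3-hydroxy-5-methoxyphenyl)dodecyl]benzene-1,3-dicarbaldehyde | COc1cc(O)cc(CCCCCCCCCCCCc2cc(C=O)c(F)c(C=O)c2)c1 | intermediate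
13 | 1⁵-methoxy-2-oxa-1(1,3),3(1,4)-dibenzenacyclopentadecaphane-3²,3⁶-dicarbaldehyde | O=Cc1cc2CCCCCCCCCCCCc3cc(OC)cc(c3)Oc1c(C=O)c2 | intermediate
14 | 1⁵-methoxy-2-oxa-1(1,3),3(1,4)-dibenzenacyclopentadecaphane-3²,3⁶-diyl diformate | O=COc1cc2CCCCCCCCCCCCc3cc(OC)cc(c3)Oc1c(OC=O)c2 | intermediate (not isolated)
15 | 1⁵-methoxy-2-oxa-1(1,3),3(1,4)-dibenzenacyclopentadecaphane-3²,3⁶-diol | COc1cc2cc(c1)Oc1c(O)cc(cc1O)CCCCCCCCCCCC2 | intermediate
16 | 2-oxa-1(1,3),3(1,4)-dibenzenacyclopentadecaphane-1⁵,3²,3⁶-triol | Oc1cc2cc(c1)Oc1c(O)cc(cc1O)CCCCCCCCCCCC2 | target

## Step count and risks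

Total step count: 10. Longest linear sequence: 8 steps (6 → 7 → 8 → 9 → 11 → 12 → 13 → 15 → 16; steps 3–10). The ring A branch (steps 1, 2) joins at step 6.

**Step 8 (key step).** The likely failure is intermolecular substitution outrunning ring closure, since a flexible 20-membered ring has a low effective molarity; this would give linear and cyclic oligomers. A second risk is base-induced loss of formyl groups if hydroxide is present. Fallback: make the ether intermolecularly and close the ring at C1–B4. From **5** and **8**, K2CO3 in DMF at room temperature should give 5-bromo-2-[3-(dodec-11-en-1-yl)-5-methoxyphenoxy]benzene-1,3-dicarbaldehyde F1. Acetalisation with ethylene glycol gives the bis-dioxolane F2. Hydroboration with 9-BBN gives the alkylborane F3. Intramolecular B-alkyl Suzuki–Miyaura coupling at high dilution (Pd(dppf)Cl2, aqueous K3PO4) gives the macrocyclic bis-dioxolane F4. Aqueous HCl returns to the route at **13**.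

**Step 9.** Hydride rather than aryl migration in the Criegee adduct would give carboxylic acids. The reaction could also stall after the first oxidation, because the twisted, doubly ortho-flanked ether oxygen donates less and the remaining formyl group deactivates the ring. Electrophilic hydroxylation of ring A by peracid is a further risk. Fallback from **13**: MeMgBr addition gives the bis(1-hydroxyethyl) macrocycle F5 (diastereomer mixture, irrelevant); Dess–Martin oxidation gives the diacetyl macrocycle F6; Baeyer–Villiger oxidation (mCPBA, CF3CO2H, CH2Cl2), in which no hydride can migrate and aryl outruns methyl, gives the bis-acetate F7; methanolysis (K2CO3, MeOH) returns at **15**.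

**Step 6.** The phenolic O–H may consume borane and leave hydroboration incomplete. Protodeboronation or β-hydride elimination at the alkylpalladium stage would return alkane or isomerised alkene. Fallback from **5**: MOMCl and iPr2NEt give 1-(dodec-11-en-1-yl)-3-methoxy-5-(methoxymethoxy)benzene F8; 9-BBN gives its alkylborane F9; coupling with **9** under the step 6 conditions gives the MOM-protected bis-dioxolane F10; 3 M HCl in THF at 50 °C removes the MOM group and both acetals and returns at **12**.

**Step 3 (with step 4).** Radical bromination may stop short or overshoot, giving mixtures of bromination levels that hydrolyse to mixed aldehydes and acids. Fallback from **6**, avoiding radical halogenation: KMnO4 in aqueous pyridine at reflux gives 5-bromo-2-fluorobenzene-1,3-dicarboxylic acid F11; BH3·THF gives (5-bromo-2-fluoro-1,3-phenylene)dimethanol F12; MnO2 in CH2Cl2 returns at **8**.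

## Further compounds

F1 | step 8 | 5-bromo-2-[3-(dodec-11-en-1-yl)-5-methoxyphenoxy]benzene-1,3-dicarbaldehyde | COc1cc(CCCCCCCCCCC=C)cc(Oc2c(C=O)cc(Br)cc2C=O)c1
F2 | step 8 | 2,2'-{5-bromo-2-[3-(dodec-11-en-1-yl)-5-methoxyphenoxy]-1,3-phenylene}bis(1,3-dioxolane) | COc1cc(CCCCCCCCCCC=C)cc(Oc2c(C3OCCO3)cc(Br)cc2C4OCCO4)c1
F3 | step 8 | 9-(12-{3-[4-bromo-2,6-bis(1,3-dioxolan-2-yl)phenoxy]-5-methoxyphenyl}dodecyl)-9-borabicyclo[3.3.1]nonane | COc1cc(CCCCCCCCCCCCB2C3CCCC2CCC3)cc(Oc4c(C5OCCO5)cc(Br)cc4C6OCCO6)c1
F4 | step 8 | 2,2'-(1⁵-methoxy-2-oxa-1(1,3),3(1,4)-dibenzenacyclopentadecaphane-3²,3⁶-diyl)bis(1,3-dioxolane) | COc1cc2cc(c1)Oc1c(C3OCCO3)cc(cc1C4OCCO4)CCCCCCCCCCCC2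
F5 | step 9 | 1,1'-(1⁵-methoxy-2-oxa-1(1,3),3(1,4)-dibenzenacyclopentadecaphane-3²,3⁶-diyl)di(ethan-1-ol), mixture of diastereomers | COc1cc2cc(c1)Oc1c(C(C)O)cc(cc1C(C)O)CCCCCCCCCCCC2
F6 | step 9 | 1,1'-(1⁵-methoxy-2-oxa-1(1,3),3(1,4)-dibenzenacyclopentadecaphane-3²,3⁶-diyl)di(ethan-1-one) | COc1cc2cc(c1)Oc1c(C(C)=O)cc(cc1C(C)=O)CCCCCCCCCCCC2
F7 | step 9 | 1⁵-methoxy-2-oxa-1(1,3),3(1,4)-dibenzenacyclopentadecaphane-3²,3⁶-diyl diacetate | COc1cc2cc(c1)Oc1c(OC(C)=O)cc(cc1OC(C)=O)CCCCCCCCCCCC2
F8 | step 6 | 1-(dodec-11-en-1-yl)-3-methoxy-5-(methoxymethoxy)benzene | COCOc1cc(OC)cc(CCCCCCCCCCC=C)c1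
F9 | step 6 | 9-{12-[3-methoxy-5-(methoxymethoxy)phenyl]dodecyl}-9-borabicyclo[3.3.1]nonane | COCOc1cc(OC)cc(CCCCCCCCCCCCB2C3CCCC2CCC3)c1
F10 | step 6 | 2,2'-(2-fluoro-5-{12-[3-methoxy-5-(methoxymethoxy)phenyl]dodecyl}-1,3-phenylene)bis(1,3-dioxolane) | COCOc1cc(OC)cc(CCCCCCCCCCCCc2cc(C3OCCO3)c(F)c(C4OCCO4)c2)c1
F11 | step 3 | 5-bromo-2-fluorobenzene-1,3-dicarboxylic acid | OC(=O)c1cc(Br)cc(C(O)=O)c1F
F12 | step 3 | (5-bromo-2-fluoro-1,3-phenylene)dimethanol | OCc1cc(Br)cc(CO)c1F
A1 | alternative 1 | 1-diazo-15-[3,5-dimethoxy-4-({[tri(propan-2-yl)silyl]ethynyl}oxy)phenyl]-3-methylidenepentadecan-2-one | COc1cc(CCCCCCCCCCCCC(=C)C(=O)C=[N+]=[N-])cc(OC)c1OC#C[Si](C(C)C)(C(C)C)C(C)C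
A2 | alternative 1 | macrocyclic phenol with triisopropylsilyl at A2, hydroxyl at A3 and methyl ethers at B2 and B6 | COc1cc2CCCCCCCCCCCCc3cc(O)c([Si](C(C)C)(C(C)C)C(C)C)c(c3)Oc1c(OC)c2
A3 | alternative 2 | 3-chloro-5-[12-(4-hydroxy-3,5-dimethoxyphenyl)dodecyl]cyclohex-2-en-1-one, racemic | COc1cc(CCCCCCCCCCCCC2CC(=O)C=C(Cl)C2)cc(OC)c1O
A4 | alternative 2 | racemic macrocyclic 3-aryloxycyclohex-2-enone (ring A in dihydro keto form, methyl ethers at B2 and B6) | COc1cc2CCCCCCCCCCCCC3CC(=O)C=C(C3)Oc1c(OC)c2
A5 | alternative 3 | methyl (E)-3-{4-[3-(9,9-bis(phenylsulfonyl)nonyl)-5-methoxyphenoxy]-3,5-dimethoxyphenyl}prop-2-en-1-yl carbonate | COC(=O)OC/C=C/c1cc(OC)c(Oc2cc(OC)cc(CCCCCCCCC(S(=O)(=O)c3ccccc3)S(=O)(=O)c4ccccc4)c2)c(OC)c1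
A6 | alternative 3 | macrocyclic (E)-styrene with a bis(phenylsulfonyl) carbon at C4, trimethyl ether | COc1cc2/C=C/CC(S(=O)(=O)c4ccccc4)(S(=O)(=O)c5ccccc5)CCCCCCCCc3cc(OC)cc(c3)Oc1c(OC)c2
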